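Everything rests on disconnecting ring A (the anisole ring: C1′ ether oxygen, C2′ OMe, C3′ and C5′ Br) at C2′–C3′ and C3′–C4′, so that C3′ and its bromine form one dibromocarbene unit. The feature exploited is that the bromine-bearing C3′ is the immediate neighbour of the methoxy-bearing C2′. Carbene insertion next to a silyl enol ether carbon gives this 2-bromo-1-oxo pattern and enlarges a cyclopentane to the six-membered ring in one operation. The precursor is the kinetic trimethylsilyl enol ether of a racemic 2-aryloxycyclopentanone, enolised away from the aryloxy carbon and already carrying the complete, benzyl-protected dibromo ring B. Aromatisation, C5′ bromination, O-methylation and debenzylation follow.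

Key step: step 4

Remark: the target is achiral; the single stereocentre of the ring-saturated intermediates is carried as the racemate and disappears on aromatisation.
Remark: the benzyl ether is kept because it tolerates the amide base, the alkoxide/carbene conditions and the brominations; with four aryl bromides present it must be removed by a Lewis acid, not by hydrogenolysis.

Step 1
Reactants: 1 2-(benzyloxy)phenol
Product: 3 2-(benzyloxy)-4,6-dibromophenol, via 2-(benzyloxy)-6-bromophenol 2 (not isolated)
Conditions: NBS (2.05 equiv), i-Pr2NH (0.1 equiv), CH2Cl2, 0 °C to rt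
Reagents that add atoms: N-bromosuccinimide, O=C1CCC(=O)N1Br
Why: Amine-mediated electrophilic aromatic bromination is steered by the free hydroxyl, so the first bromine should enter ortho (C6) and the second para (C4) to OH, both meta to the benzyloxy group, which is the ring B pattern of the target.

Step 2
Reactants: 3 2-(benzyloxy)-4,6-dibromophenol; 4 racemic 2-chlorocyclopentan-1-one
Product: 5 racemic 2-[2-(benzyloxy)-4,6-dibromophenoxy]cyclopentan-1-one
Conditions: K2CO3, DMF, 50 °C
Reagents that add atoms: none
Why: Williamson-type SN2 displacement of the carbonyl-activated secondary chloride by the phenoxide of the acidic dibromophenol should form the alkyl aryl ether; the new stereocentre arises as a racemate and is erased in step 5.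

Step 3
Reactants: 5 racemic 2-[2-(benzyloxy)-4,6-dibromophenoxy]cyclopentan-1-one
Product: 7 racemic {[5-(2-(benzyloxy)-4,6-dibromophenoxy)cyclopent-1-en-1-yl]oxy}trimethylsilane, via lithium enolate 6 (not isolated)
Conditions: LiN(i-Pr)2 (1.05 equiv) added to 5 and TMSCl (3 equiv), THF, −78 °C; pentane, filtration, concentration; used crude
Reagents that add atoms: chlorotrimethylsilane, C[Si](C)(C)Cl
Why: Kinetic deprotonation by the bulky amide should take a proton from the open C5 methylene and not the tertiary C2–H, which is shielded by the 2,6-disubstituted aryloxy group and disfavoured by oxygen lone-pair repulsion; immediate O-silylation at −78 °C prevents equilibration (kinetic enolate trapping), and near-stoichiometric base limits metalation of ring B between its bromines.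

Step 4
Reactants: 7 racemic {[5-(2-(benzyloxy)-4,6-dibromophenoxy)cyclopent-1-en-1-yl]oxy}trimethylsilane; 8 bromoform
Product: 10 racemic 6-[2-(benzyloxy)-4,6-dibromophenoxy]-2-bromocyclohex-2-en-1-one, via dibromocyclopropane 9 (not isolated)
Conditions: CHBr3 (2 equiv), KOt-Bu (1.8 equiv, in portions), hexane–toluene, −30 °C to rt; then 60 °C; aq. NaHCO3
Reagents that add atoms: bromoform (8), BrC(Br)Br
Why: α-Elimination of HBr from bromoform by KOt-Bu generates singlet dibromocarbene, which adds in a concerted [2+1] cycloaddition to the most electron-rich π bond of 7, the silyl enol ether C1=C2, to give the 6,6-dibromobicyclo[3.1.0]hexane 9. The endo bromide then ionises with help from the siloxy oxygen while the shared C1–C5 bond of 9 breaks in a thermally allowed two-electron disrotatory electrocyclic opening, and bromide strips the silyl group from the resulting 2-bromo oxyallyl cation to release enone 10. The closest known reaction type is the dihalocarbene ring enlargement of cyclic silyl enol ethers to 2-halocycloalk-2-enones, applied here to an α′-aryloxy substrate. The six-membered ring is not closed by a cyclisation: it arises by insertion of the carbene carbon between the two former enol ether carbons, that is by cyclopropanation followed by cleavage of the zero-atom bridge. No stereocentre is created, since both new bonds end at sp2 carbons, and the racemic aryloxy-bearing carbon is a spectator that becomes aromatic in step 5. The step needs regioselectivity, which is fixed by the position of the enol ether double bond set in step 3, and chemoselectivity for that alkene over the two arenes and the benzylic C–H bonds, which the high nucleophilicity of the siloxy alkene toward the electrophilic carbene secures.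

Step 5
Reactants: 10 racemic 6-[2-(benzyloxy)-4,6-dibromophenoxy]-2-bromocyclohex-2-en-1-one
Product: 12 2-[2-(benzyloxy)-4,6-dibromophenoxy]-6-bromophenol, via bromoketone 11 (not isolated)
Conditions: PhNMe3Br3 (1.05 equiv), THF, 0 °C to rt; concentrate; Li2CO3, LiBr, DMF, 100 °C
Reagents that add atoms: none
Why: Acid-catalysed enol bromination at C6 followed by carbonate-mediated dehydrobromination should give a cyclohexadienone that tautomerises irreversibly to the phenol (bromination–dehydrobromination aromatisation of a cyclohexenone); bromination at C4 instead would lose HBr to the same phenol, so the result should not depend on the site of enolisation.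

Step 6
Reactants: 12 2-[2-(benzyloxy)-4,6-dibromophenoxy]-6-bromophenol
Product: 13 2-[2-(benzyloxy)-4,6-dibromophenoxy]-4,6-dibromophenol
Conditions: NBS (1.0 equiv), MeCN, 0 °C
Reagents that add atoms: N-bromosuccinimide, O=C1CCC(=O)N1Br
Why: Electrophilic aromatic bromination of the free phenol should go only para to OH (future C5′), because both ortho positions are occupied and ring B is deactivated by two bromines; it is done before methylation so that the hydroxyl is the controlling director.

Step 7
Reactants: 13 2-[2-(benzyloxy)-4,6-dibromophenoxy]-4,6-dibromophenol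
Product: 14 1-(benzyloxy)-3,5-dibromo-2-(3,5-dibromo-2-methoxyphenoxy)benzene
Conditions: MeI, K2CO3, DMF, rt
Reagents that add atoms: iodomethane, CI
Why: Williamson O-methylation of the only acidic site, the dibromophenoxide, should be clean since no other nucleophilic group is present.

Step 8
Reactants: 14 1-(benzyloxy)-3,5-dibromo-2-(3,5-dibromo-2-methoxyphenoxy)benzene
Product: 16 3,5-dibromo-2-(3,5-dibromo-2-methoxyphenoxy)phenol, via aryloxydichloroborane 15 (not isolated)
Conditions: BCl3 (3 equiv), C6HMe5 (3 equiv), CH2Cl2, −78 °C; then H2O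
Reagents that add atoms: none
Why: Lewis-acid debenzylation with a cation scavenger: BCl3 activates the benzyl ether, the benzyl cation is captured by pentamethylbenzene (Friedel–Crafts alkylation) and hydrolysis of the B–O bond frees the phenol, while at −78 °C the methyl ether and the four aryl bromides should remain untouched.

Compound list
1 | 2-(benzyloxy)phenol | Oc1ccccc1OCc1ccccc1 | starting material
2 | 2-(benzyloxy)-6-bromophenol | Oc1c(Br)cccc1OCc1ccccc1 | intermediate (not isolated)
3 | 2-(benzyloxy)-4,6-dibromophenol | Oc1c(OCc2ccccc2)cc(Br)cc1Br | intermediate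
4 | 2-chlorocyclopentan-1-one (racemic) | O=C1CCCC1Cl | starting material
5 | 2-[2-(benzyloxy)-4,6-dibromophenoxy]cyclopentan-1-one (racemic) | O=C1CCCC1Oc1c(OCc2ccccc2)cc(Br)cc1Br | intermediate
6 | lithium 5-[2-(benzyloxy)-4,6-dibromophenoxy]cyclopent-1-en-1-olate (racemic) | [Li+].[O-]C1=CCCC1Oc1c(OCc2ccccc2)cc(Br)cc1Br | intermediate (not isolated)
7 | {[5-(2-(benzyloxy)-4,6-dibromophenoxy)cyclopent-1-en-1-yl]oxy}trimethylsilane (racemic) | C[Si](C)(C)OC1=CCCC1Oc1c(OCc2ccccc2)cc(Br)cc1Br | intermediate
8 | bromoform | BrC(Br)Br | starting material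
9 | {[2-(2-(benzyloxy)-4,6-dibromophenoxy)-6,6-dibromobicyclo[3.1.0]hexan-1-yl]oxy}trimethylsilane (racemic, mixture of diastereomers) | C[Si](C)(C)OC12C(Oc3c(OCc4ccccc4)cc(Br)cc3Br)CCC1C2(Br)Br | intermediate (not isolated)
10 | 6-[2-(benzyloxy)-4,6-dibromophenoxy]-2-bromocyclohex-2-en-1-one (racemic) | O=C1C(Br)=CCCC1Oc1c(OCc2ccccc2)cc(Br)cc1Br | intermediate
11 | 6-[2-(benzyloxy)-4,6-dibromophenoxy]-2,6-dibromocyclohex-2-en-1-one (racemic) | O=C1C(Br)=CCCC1(Br)Oc1c(OCc2ccccc2)cc(Br)cc1Br | intermediate (not isolated)
12 | 2-[2-(benzyloxy)-4,6-dibromophenoxy]-6-bromophenol | Oc1c(Br)cccc1Oc1c(OCc2ccccc2)cc(Br)cc1Br | intermediate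
13 | 2-[2-(benzyloxy)-4,6-dibromophenoxy]-4,6-dibromophenol | Oc1c(Br)cc(Br)cc1Oc1c(OCc2ccccc2)cc(Br)cc1Br | intermediate
14 | 1-(benzyloxy)-3,5-dibromo-2-(3,5-dibromo-2-methoxyphenoxy)benzene | COc1c(Br)cc(Br)cc1Oc1c(OCc2ccccc2)cc(Br)cc1Br | intermediate
15 | [3,5-dibromo-2-(3,5-dibromo-2-methoxyphenoxy)phenoxy]dichloroborane | COc1c(Br)cc(Br)cc1Oc1c(OB(Cl)Cl)cc(Br)cc1Br | intermediate (not isolated)
16 | 3,5-dibromo-2-(3,5-dibromo-2-methoxyphenoxy)phenol | COc1c(Br)cc(Br)cc1Oc1c(O)cc(Br)cc1Br | target

Total step count: 8. Longest linear sequence: 8 steps (from 1).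

Steps most likely to fail

Step 4. The silyl enol ether may be cleaved by tert-butoxide before the carbene is captured, or the cyclopropane may ionise without clean ring enlargement. The fallback gives up the ring enlargement and buys the six-membered ring. Setting out from 3, alkylation with commercial 2-chlorocyclohexanone (O=C1CCCCC1Cl; K2CO3, DMF, 50 °C) should give racemic 2-[2-(benzyloxy)-4,6-dibromophenoxy]cyclohexan-1-one F1. Twofold α-bromination (PhNMe3Br3, 2 equiv, THF) should lead to 2-[2-(benzyloxy)-4,6-dibromophenoxy]-2,6-dibromocyclohexan-1-one F2, and double dehydrobromination (Li2CO3, LiBr, DMF, 120 °C) to 2-[2-(benzyloxy)-4,6-dibromophenoxy]phenol F3. Hydroxyl-directed dibromination of this phenol (NBS, 2 equiv, i-Pr2NH cat., CH2Cl2), which passes through 12, comes back to the route at 13.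

Step 3. Regiocontrol may be lost through deprotonation on the aryloxy-bearing side or through enolate equilibration, and the amide base may metalate ring B. The fallback replaces the kinetic enolate by an enamine formed under thermodynamic control. Setting out from 5, condensation with morpholine (TsOH cat., toluene, azeotropic removal of water) should give 4-{5-[2-(benzyloxy)-4,6-dibromophenoxy]cyclopent-1-en-1-yl}morpholine F4, in which allylic strain places the double bond on the unsubstituted side. Dibromocarbene (CHBr3, KOt-Bu, hexane–toluene, −30 °C to rt) should add to give 4-[2-(2-(benzyloxy)-4,6-dibromophenoxy)-6,6-dibromobicyclo[3.1.0]hexan-1-yl]morpholine F5. Nitrogen-assisted opening of this adduct should give 4-{6-[2-(benzyloxy)-4,6-dibromophenoxy]-2-bromocyclohex-2-en-1-ylidene}morpholin-4-ium bromide F6. Hydrolysis with dilute aqueous acid comes back to the route at 10.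

Step 5. Bromination may be unselective (addition to the bromoalkene or over-bromination), the aryloxy group may be lost by ionisation of the α-bromo-α-aryloxy ketone, or HBr may attack the benzyl ether. The fallback avoids halogenation and dehydrogenates a preformed dienol ether instead. Setting out from 10, silylation (TBSOTf, Et3N, CH2Cl2, 0 °C) should give {[2-(2-(benzyloxy)-4,6-dibromophenoxy)-6-bromocyclohexa-1,5-dien-1-yl]oxy}(tert-butyl)dimethylsilane F7. Oxidation with DDQ (dioxane, rt) should aromatise it to tert-butyl{2-[2-(benzyloxy)-4,6-dibromophenoxy]-6-bromophenoxy}dimethylsilane F8. Desilylation with tetrabutylammonium fluoride (THF, 0 °C) comes back to the route at 12.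

Further compounds
F1 | step 4 | 2-[2-(benzyloxy)-4,6-dibromophenoxy]cyclohexan-1-one (racemic) | O=C1CCCCC1Oc1c(OCc2ccccc2)cc(Br)cc1Br
F2 | step 4 | 2-[2-(benzyloxy)-4,6-dibromophenoxy]-2,6-dibromocyclohexan-1-one (racemic, mixture of diastereomers) | O=C1C(Br)CCCC1(Br)Oc1c(OCc2ccccc2)cc(Br)cc1Br
F3 | step 4 | 2-[2-(benzyloxy)-4,6-dibromophenoxy]phenol | Oc1ccccc1Oc1c(OCc2ccccc2)cc(Br)cc1Br
F4 | step 3 | 4-{5-[2-(benzyloxy)-4,6-dibromophenoxy]cyclopent-1-en-1-yl}morpholine (racemic) | O1CCN(CC1)C1=CCCC1Oc1c(OCc2ccccc2)cc(Br)cc1Br
F5 | step 3 | 4-[2-(2-(benzyloxy)-4,6-dibromophenoxy)-6,6-dibromobicyclo[3.1.0]hexan-1-yl]morpholine (racemic, mixture of diastereomers) | O1CCN(CC1)C12C(Oc3c(OCc4ccccc4)cc(Br)cc3Br)CCC1C2(Br)Br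
F6 | step 3 | 4-{6-[2-(benzyloxy)-4,6-dibromophenoxy]-2-bromocyclohex-2-en-1-ylidene}morpholin-4-ium bromide (racemic) | O1CC[N+](CC1)=C1C(Br)=CCCC1Oc1c(OCc2ccccc2)cc(Br)cc1Br.[Br-]
F7 | step 5 | {[2-(2-(benzyloxy)-4,6-dibromophenoxy)-6-bromocyclohexa-1,5-dien-1-yl]oxy}(tert-butyl)dimethylsilane | CC(C)(C)[Si](C)(C)OC1=C(Oc2c(OCc3ccccc3)cc(Br)cc2Br)CCC=C1Br
F8 | step 5 | tert-butyl{2-[2-(benzyloxy)-4,6-dibromophenoxy]-6-bromophenoxy}dimethylsilane | CC(C)(C)[Si](C)(C)Oc1c(Br)cccc1Oc1c(OCc2ccccc2)cc(Br)cc1Br
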